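## The problem

The target is a C27 apocarotenoid furanoid oxide, (3S,5R,8S,9Z)-5,8-epoxy-5,8-dihydro-10'-apo-β-carotene-3,10'-diol. Ring A (cyclohexane C1–C6) is fused through the C5–C6 bond to ring B (2,5-dihydrofuran O–C5–C6=C7–C8), and C8 carries a hexaene chain that ends in an allylic alcohol at C10'. There are three stereocentres: C3 (secondary carbinol), C5 (fully substituted, bearing methyl, the ring oxygen, C4 and C6) and C8 (the allylic ether carbon). Only C8 can easily come from the chiral pool. It can steer C5 across the ring oxygen if C5 is formed from a planar centre. Once C5 is fixed, the ring fusion holds the C5 methyl axial, and together with the axial C1 methyl it shields one face of a C3 carbonyl, so C5 can in turn control C3. The chain must be joined with a Z trisubstituted C9=C10 bond and E geometry elsewhere. The sensitive elements are: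

- the C8–O bond, an allylic ether that becomes doubly allylic once C9=C10 exists and then ionises with acid;
- the 9Z bond and the polyene, which isomerise or oxidise with acid, iodine, light and air;
- the carbonyl intermediates on the way, which carry β-alkoxy or α-alkoxy-allylic hydrogens and are base-labile.

The feature that opens the key step is C5 itself. With the C4–C5 bond removed, C5 is the carbonyl carbon of a γ-substituted butenolide plus a methyl group. As a cation it is stabilised by the ring oxygen, and C4 can be the terminal carbon of an enol silane on the four-carbon arm that C6 already carries.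

## Retrosynthesis

Carotenoid locants are used for the core throughout (C1 = CMe2, C3 = carbinol, C5 = O-bearing quaternary carbon, C6 = sp2 ring-fusion carbon, C7 = ring-B CH=, C8 = OCH, C9 = first chain carbon).

**Polyene end (C10' alcohol, C11=C12).** Target 32 is traced to ethyl ester 31, so that the free allylic alcohol appears only in the last, neutral reduction. Ester 31 is cut at C11=C12 into the ring-side C15 phosphonium salt 26 and the C12 ester-aldehyde 29. This bond is a disubstituted alkene next to the C13 methyl, so its Z isomer is a hindered cis bond that relaxes thermally to E. Cutting at C9=C10 instead would ask an olefination to make the Z trisubstituted bond. Aldehyde 29 comes in one step from the commercial C10 dialdehyde 27 and triethyl phosphonoacetate 28. The forward Wittig reaction must keep the 9Z bond and must not let the ylide expel the C8 oxygen.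

**C9 substituents (C9–CH3, C9=C10, C10–C11).** Salt 26 goes back through the (9Z)-diol 24 to enoate 23, and 23 is cut at the C9–CH3 bond to ynoate 22. Syn addition of a methylcuprate to an ynoate places the methyl cis to H10 and therefore C8 cis to C11. An olefination of a C9 methyl ketone would favour the unwanted 9E isomer. Ynoate 22 comes from dibromoalkene 20 and this from aldehyde 19, the oxidation product of diol 18. The forward steps must never expose aldehyde 19 to base, because H8 is α-alkoxy and allylic.

**C3 carbinol (C3–H).** Alcohol 17, the silyl ether of 18, is traced to ketone 16. The cut removes one stereocentre and asks only that hydride arrive from the equatorial side of a ketone whose axial face is blocked by two methyl groups.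

**Ring A (C4–C5), the key cut.** Ketone 16 is opened at C4–C5 to the monocyclic silyl ketal 14, in which C5 is the ketal carbon of a 2-methyl-2-silyloxy-2,5-dihydrofuran and C4 is the CH2 terminus of an enol silane. Cutting O–C5, C1–C6 or C8–C9 instead would keep ring A and ask for the quaternary C5 stereocentre from a separate operation. The C4–C5 cut removes a ring and a stereocentre together and leaves a precursor with one stereocentre. The forward reaction must close the six-membered ring faster than the cation loses H8, must attack C5 and not C7, and must do so anti to the C8 substituent.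

**C5 methyl and enol silane.** Ketal 14 comes from butenolide 12 by addition of methyllithium to the lactone carbonyl (C5–CH3 bond) and silylation of the tetrahedral alkoxide. The enol silane of 12 comes from methyl ketone 11. The enol silane has to be in place before methyllithium, since it is the only form of the C3 ketone that survives it. The forward enolisation must distinguish the ketone methyl from H8 of the butenolide.

**Butenolide (C6=C7, C6–C7, lactone C–O).** Butenolide 11 is traced through hydroxy lactone 9 and diol 8 to the open aldol adduct 7, and 7 is cut at C6–C7 into ester 4 and (R)-glyceraldehyde acetonide 5. An olefination with an α-tert-alkyl phosphonoacetate would need a very hindered carbanion and Z selectivity. The aldol–lactonisation–elimination sequence needs neither, because both new centres are erased and the lactone fixes the alkene geometry. C8 is the carbon already present in 5.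

**Quaternary C1 (C1–C6).** Ester 4 is the ketal of keto ester 3, which is cut at C1–C6 into mesityl oxide 1 and the acetate ketene silyl acetal 2. The forward conjugate addition must reach a β,β-disubstituted enone, which a Lewis-acid-mediated Mukaiyama–Michael addition does.

## Roads not taken

Alternative 1: The cut is C8–C9. In the forward sense Me3SiOTf ionises the C8 methyl acetal A1 to an oxocarbenium ion conjugated with C6=C7. The (Z)-alkenylstannane carbon C9, held on a diisopropylsilylene bridge from O3, attacks C8 and gives the bridged furanoid A2 through a temporary 11-membered ring.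
- Merits: the cation cannot aromatise because C5 is already quaternary; the tether delivers C9 to the face of O3, which is the face required; the 9Z alkene and three chain carbons arrive in the same event.
- Weak points: the closure passes through an 11-membered transition state; the trisubstituted alkenylstannane is open to protodestannylation and the silylene to cleavage by the silyl triflate; and A1 presupposes the bicyclic core with C5 already set, which is the hardest part of the molecule.
- Comparison: for the chain this road is better, since it does in one step what the chosen plan does in steps 11–16. The chosen plan sets against it a key step that builds ring A and the quaternary stereocentre that alternative 1 takes for granted, through a six-membered closure.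

Alternative 2: The cut is O–C5. Cu(CF3COCHCOCF3)2 (divalent copper) opens the cis-7,8-epoxide A3 at allylic C7; the oxygen stays on C8 and closes on C5, giving the 8-alkynyl furanoid A4 with the alkene moved to C6=C7.
- Merits: the step is catalytic and atom-economical; ring expansion of vinyl oxiranes to 2,5-dihydrofurans is an established reaction class; C3 is in place from the start; and the alkyne at C8 is ready for the chain.
- Weak points: A3 needs an enantiopure cis-epoxide next to a tetrasubstituted ring alkene; the oxygen must bond to the fully substituted terminus C5; and the C5 face is chosen only by the remote C3 substituent and by whatever memory of the epoxide survives ionisation at C7.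
- Comparison: in step count this road is probably shorter and its key step is catalytic, which the chosen plan cannot match. The chosen plan sets against it a chiral-pool C8 that needs no asymmetric epoxidation, and a relay C8 → C5 → C3 in which each new centre is read from a defined feature of the substrate.

Alternative 3: The cut is C1–C6. Pd(OAc)2 with PPh3 and HCO2Na (zerovalent palladium formed in situ) inserts into the C6–I bond of iododihydrofuran A5; the alkenylpalladium adds 6-exo-trig to the isopropenyl group, and formate reduces the neopentylpalladium to the second C1 methyl, giving A6.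
- Merits: reductive Heck cyclisations of this type are well precedented; the neopentyl intermediate has no β-hydrogen; and C3 needs no late reduction.
- Weak points: the key step creates no stereocentre, so C3, the quaternary C5 and C8 of A5 must each be set beforehand; A5 and A6 are allylic ethers at both C5 and C8 and may ionise on palladium; and the neopentylpalladium may add to C6=C7 before formate intercepts it.
- Comparison: as a ring closure this step is more secure than a cationic closure that competes with aromatisation. The chosen plan accepts the less certain closure because it forms ring A and the quaternary stereocentre in one step from a precursor with a single stereocentre.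

Key step: step 9

Assumption: the C9=C10 bond of the target is Z as written in the SMILES (C8 and C11 cis), and all other chain double bonds are E.

## Route

Step 1
Reactants: 1 mesityl oxide; 2 tert-butyl[(1-methoxyethenyl)oxy]dimethylsilane
Product: 3 methyl 3,3-dimethyl-5-oxohexanoate
Conditions: TiCl4, CH2Cl2, −78 °C; aq. K2CO3
Reagents that add atoms: none
Why: Mukaiyama–Michael addition: TiCl4 activates the enone and the ketene silyl acetal adds to the β,β-disubstituted carbon, forming the C1–C6 bond and the quaternary C1; no stereocentre is formed.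

Step 2
Reactants: 3 methyl 3,3-dimethyl-5-oxohexanoate
Product: 4 methyl 5,5-dimethoxy-3,3-dimethylhexanoate
Conditions: HC(OMe)3, MeOH, p-TsOH·H2O (cat.), rt; NaHCO3
Reagents that add atoms: trimethyl orthoformate, COC(OC)OC; methanol, CO
Why: Acid-catalysed ketalisation with the orthoformate as water scavenger masks the ketone, which is more acidic than the ester, so that C6 can be deprotonated in step 3.

Step 3
Reactants: 4 methyl 5,5-dimethoxy-3,3-dimethylhexanoate; 5 (R)-2,3-O-isopropylideneglyceraldehyde
Product: 7 methyl 2-{[(4R)-2,2-dimethyl-1,3-dioxolan-4-yl](hydroxy)methyl}-5,5-dimethoxy-3,3-dimethylhexanoate (diastereomers at C6 and C7), via lithium enolate 6 (not isolated)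
Conditions: LiN(i-Pr)2, THF, −78 °C; then 5, −78 °C; aq. NH4Cl
Reagents that add atoms: none
Why: Lithium ester enolate aldol addition forms C6–C7; C8 is carried unchanged from 5, and the two new centres need no control because both become sp2 in step 6.

Step 4
Reactants: 7 aldol adduct
Product: 8 (5R)-4-hydroxy-5-(hydroxymethyl)-3-(2-methyl-4-oxopentan-2-yl)oxolan-2-one (diastereomers at C6 and C7)
Conditions: 1 M HCl, THF, rt; toluene azeotrope
Reagents that add atoms: water, O
Why: Acid hydrolysis removes the acetonide and the dimethyl ketal, and the freed C8 hydroxyl lactonises onto the ester, the five-membered lactone being preferred over the six-membered one as in 2-deoxypentonolactones; C8 is not touched.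

Step 5
Reactants: 8 keto lactone diol
Product: 9 (5R)-5-{[(tert-butyldiphenylsilyl)oxy]methyl}-4-hydroxy-3-(2-methyl-4-oxopentan-2-yl)oxolan-2-one
Conditions: TBDPSCl, imidazole, CH2Cl2, 0 °C
Reagents that add atoms: tert-butyl(chloro)diphenylsilane, CC(C)(C)[Si](Cl)(c1ccccc1)c2ccccc2
Why: Selective silylation of the primary hydroxyl with a bulky silyl chloride; this group is kept as the large C8 substituent that shields one face of the cation in step 9.

Step 6
Reactants: 9 hydroxy lactone silyl ether
Product: 11 (5S)-5-{[(tert-butyldiphenylsilyl)oxy]methyl}-3-(2-methyl-4-oxopentan-2-yl)furan-2(5H)-one, via C7 mesylate 10 (not isolated)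
Conditions: MsCl, Et3N, CH2Cl2, 0 °C → rt
Reagents that add atoms: none
Why: Mesylation of the C7 hydroxyl and E1cB elimination of the β-mesyloxy lactone by the amine give the butenolide; both diastereomers converge, and any hemiketal tautomer between O7 and C3 is drained through its open form.

Step 7
Reactants: 11 keto butenolide
Product: 12 (5S)-3-{4-[(tert-butyldimethylsilyl)oxy]-2-methylpent-4-en-2-yl}-5-{[(tert-butyldiphenylsilyl)oxy]methyl}furan-2(5H)-one
Conditions: TBSCl, KN(SiMe3)2 (added last), THF, −78 °C; pH 7 buffer
Reagents that add atoms: tert-butyl(chloro)dimethylsilane, CC(C)(C)[Si](C)(C)Cl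
Why: Kinetic enolisation and in situ O-silylation of the methyl ketone at its unhindered methyl group (C4); the C2 methylene is neopentylic and H8 is a shielded tertiary hydrogen, so both should react more slowly with the bulky amide, and the resulting silyl enol ether tolerates methyllithium at −78 °C.

Step 8
Reactants: 12 enol silane butenolide
Product: 14 tert-butyl{[(2S)-4-{4-[(tert-butyldimethylsilyl)oxy]-2-methylpent-4-en-2-yl}-5-methyl-5-[(trimethylsilyl)oxy]-2,5-dihydrofuran-2-yl]methoxy}diphenylsilane (C5 epimers), via lithium lactolate 13 (not isolated)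
Conditions: MeLi (1.05 equiv), THF, −78 °C; Me3SiCl, −78 → −30 °C; cold aq. NaHCO3; used crude
Reagents that add atoms: methyllithium, [Li]C; chlorotrimethylsilane, C[Si](C)(C)Cl
Why: 1,2-Addition of methyllithium to the lactone carbonyl gives a tetrahedral lithium alkoxide that persists at −78 °C and is O-silylated in the flask before it can lose water to the furan; both C5 epimers are acceptable because C5 becomes planar in step 9.

Step 9
Reactants: 14 silyl ketal with enol silane arm
Product: 16 (2S,7aR)-2-{[(tert-butyldiphenylsilyl)oxy]methyl}-4,4,7a-trimethyl-4,5,7,7a-tetrahydro-1-benzofuran-6(2H)-one [(5R,8S) in carotenoid locants], via oxocarbenium triflate 15 (not isolated)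
Conditions: Me3SiOTf (0.2 equiv), 2,6-di-tert-butyl-4-methylpyridine (0.3 equiv), CH2Cl2, −78 °C; aq. NaHCO3
Reagents that add atoms: none
Why: Me3SiOTf removes the C5 silyloxy group as a disiloxane and gives oxocarbenium ion 15, planar at C5 and conjugated with C6=C7; the enol silane carbon C4 adds to C5, and loss of the silyl group from the resulting silyloxycarbenium ion leaves the C3 ketone and returns a silyl triflate that carries the chain. The closest known reaction type is the Mukaiyama-type addition of silyl enol ethers to cyclic oxocarbenium ions generated from 2-alkoxy-2,5-dihydrofurans, used here intramolecularly. Ring A closes in a chair-like 6-(enolendo)-exo-trig mode. The new stereocentre C5 is controlled by C8: C4 should approach the face of ring B opposite to the silyloxymethyl group, which places the C5 methyl cis to C9 (5R from 8S). Two selectivities are needed: bond formation must outrun loss of H8, which would give the aromatic furan and erase C8, and C4 must attack C5 and not the vinylogous position C7, which would also give a six-membered ring. The first is served by the tethered nucleophile, the low temperature, a hindered pyridine that traps protons but does not deprotonate carbocations, and the fact that the product can no longer aromatise; the second by the charge at the oxygen-bearing C5 and by allylic strain between the C5 methyl and the C1 gem-dimethyl group, which keeps C2 out of the ring-B plane on the C5 side.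

Step 10
Reactants: 16 bicyclic ketone
Product: 17 (2S,6S,7aR)-2-{[(tert-butyldiphenylsilyl)oxy]methyl}-4,4,7a-trimethyl-2,4,5,6,7,7a-hexahydro-1-benzofuran-6-ol [(3S,5R,8S)]
Conditions: LiBH(s-Bu)3, THF, −78 °C; NaBO3·4H2O work-up
Reagents that add atoms: none
Why: Substrate-controlled hydride reduction: the ring fusion holds the C5 methyl axial, and with the axial C1 methyl it blocks the axial face of the C3 carbonyl, so the bulky borohydride adds from the equatorial side and gives the axial (3S) alcohol cis to the C5 methyl. Reducing before any basic step also removes the β-alkoxy ketone, which could open ring B by E1cB.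

Step 11
Reactants: 17 silyl ether alcohol
Product: 18 (2S,6S,7aR)-2-(hydroxymethyl)-4,4,7a-trimethyl-2,4,5,6,7,7a-hexahydro-1-benzofuran-6-ol
Conditions: Bu4NF, THF, 0 °C → rt
Reagents that add atoms: none
Why: Fluoride cleavage of the silyl ether; no stereocentre is affected.

Step 12
Reactants: 18 diol
Product: 19 (2S,6S,7aR)-6-hydroxy-4,4,7a-trimethyl-2,4,5,6,7,7a-hexahydro-1-benzofuran-2-carbaldehyde
Conditions: 2,2,6,6-tetramethylpiperidine-1-oxyl (cat.), PhI(OAc)2, CH2Cl2, 0 °C → rt; used at once
Reagents that add atoms: none
Why: Nitroxyl-catalysed oxidation is selective for the primary alcohol over the hindered axial secondary one and needs no base, which matters because H8 of the aldehyde is α-alkoxy and allylic.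

Step 13
Reactants: 19 aldehyde
Product: 20 (2S,6S,7aR)-2-(2,2-dibromoethenyl)-4,4,7a-trimethyl-2,4,5,6,7,7a-hexahydro-1-benzofuran-6-ol
Conditions: CBr4, PPh3, Zn, CH2Cl2, rt (ylide preformed); then 19, 0 °C
Reagents that add atoms: carbon tetrabromide, BrC(Br)(Br)Br
Why: First stage of the Corey–Fuchs sequence, a Wittig reaction with the weakly basic dibromomethylene ylide, chosen over base-mediated diazophosphonate homologation to avoid enolisation at C8.

Step 14
Reactants: 20 dibromoalkene
Product: 22 methyl 3-{(2S,6S,7aR)-6-[(methoxycarbonyl)oxy]-4,4,7a-trimethyl-2,4,5,6,7,7a-hexahydro-1-benzofuran-2-yl}prop-2-ynoate, via dilithium alkoxide acetylide 21 (not isolated)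
Conditions: n-BuLi (3.2 equiv), THF, −78 °C; ClCO2Me (excess), −78 → 0 °C
Reagents that add atoms: methyl chloroformate, COC(=O)Cl
Why: Bromine–lithium exchange and Fritsch–Buttenberg–Wiechell rearrangement give the lithium acetylide, which is C-acylated by the chloroformate; the C3 alkoxide is acylated as well, and the carbonate protects C3 until step 16 removes it.

Step 15
Reactants: 22 ynoate carbonate
Product: 23 methyl (2Z)-3-{(2S,6S,7aR)-6-[(methoxycarbonyl)oxy]-4,4,7a-trimethyl-2,4,5,6,7,7a-hexahydro-1-benzofuran-2-yl}but-2-enoate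
Conditions: Me2CuLi (from CuI and MeLi), THF, −78 °C; MeOH, −78 °C; aq. NH4Cl
Reagents that add atoms: lithium dimethylcuprate, [Li+].C[Cu-]C
Why: Syn carbocupration of the ynoate puts the methyl on C9 cis to H10, hence C8 cis to C11 (9Z); protonation at −78 °C precedes equilibration of the alkenylcopper through its allenolate form.

Step 16
Reactants: 23 (Z)-enoate carbonate
Product: 24 (2S,6S,7aR)-2-[(2Z)-4-hydroxybut-2-en-2-yl]-4,4,7a-trimethyl-2,4,5,6,7,7a-hexahydro-1-benzofuran-6-ol
Conditions: (i-Bu)2AlH (excess), CH2Cl2, −78 → 0 °C; Rochelle salt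
Reagents that add atoms: none
Why: Hydride reduction of the enoate to the allylic alcohol leaves the Z double bond alone, and the same reagent cleaves the C3 carbonate, so no separate deprotection is needed.

Step 17
Reactants: 24 (9Z)-C15 diol
Product: 26 {(2Z)-3-[(2S,6S,7aR)-6-hydroxy-4,4,7a-trimethyl-2,4,5,6,7,7a-hexahydro-1-benzofuran-2-yl]but-2-en-1-yl}triphenylphosphonium bromide, via allylic bromide 25 (not isolated)
Conditions: CBr4 (1.05 equiv), PPh3 (2.2 equiv), CH2Cl2, 0 °C → rt, dark
Reagents that add atoms: triphenylphosphine, c1ccc(cc1)P(c2ccccc2)c3ccccc3; carbon tetrabromide, BrC(Br)(Br)Br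
Why: Appel bromination of the primary allylic alcohol under neutral conditions, then SN2 displacement by the second equivalent of phosphine, gives the Wittig salt. Acid is avoided because C8 is now a doubly allylic ether, and the hindered axial C3 hydroxyl should not react.

Step 18
Reactants: 27 (2E,4E,6E)-2,7-dimethylocta-2,4,6-trienedial; 28 triethyl phosphonoacetate
Product: 29 ethyl (2E,4E,6E,8E)-4,9-dimethyl-10-oxodeca-2,4,6,8-tetraenoate
Conditions: NaH, THF, 0 °C; added to 27 (3 equiv), 0 °C → rt
Reagents that add atoms: none
Why: Horner–Wadsworth–Emmons olefination of one aldehyde of the symmetrical dialdehyde, which is kept in excess to favour mono-olefination; the stabilised phosphonate anion gives the E alkene (C11'=C12').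

Step 19
Reactants: 26 C15 phosphonium bromide; 29 C12 ester-aldehyde
Product: 31 ethyl (2E,4E,6E,8E,10E,12Z)-13-[(2S,6S,7aR)-6-hydroxy-4,4,7a-trimethyl-2,4,5,6,7,7a-hexahydro-1-benzofuran-2-yl]-4,9-dimethyltetradeca-2,4,6,8,10,12-hexaenoate, via 11Z ester 30 (not isolated)
Conditions: NaOEt, EtOH–CH2Cl2, 0 °C → rt, dark; then heptane, 80 °C
Reagents that add atoms: none
Why: Wittig olefination forms C11=C12; C15 allylic ylides of this kind are known to keep a 9Z bond, and the hindered 11Z isomer 30 that forms beside the E isomer should relax thermally to 11E while the unhindered 9Z bond persists. The ylide is generated at 0 °C in the presence of the aldehyde so that it is consumed before it can expel the C8 oxygen.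

Step 20
Reactants: 31 C27 ester
Product: 32 (3S,5R,8S,9Z)-5,8-epoxy-5,8-dihydro-10'-apo-β-carotene-3,10'-diol (CNP0263491.3)
Conditions: (i-Bu)2AlH, CH2Cl2, −78 °C; Rochelle salt; dark, argon
Reagents that add atoms: none
Why: Hydride reduction of the conjugated ester to the primary allylic alcohol at low temperature with a neutral work-up, so that no acid can ionise the C8–O bond or isomerise the polyene.

## Compound list

1 | mesityl oxide (4-methylpent-3-en-2-one) | CC(=O)C=C(C)C | starting material
2 | tert-butyl[(1-methoxyethenyl)oxy]dimethylsilane | COC(=C)O[Si](C)(C)C(C)(C)C | starting material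
3 | methyl 3,3-dimethyl-5-oxohexanoate | COC(=O)CC(C)(C)CC(C)=O | intermediate
4 | methyl 5,5-dimethoxy-3,3-dimethylhexanoate | COC(=O)CC(C)(C)CC(C)(OC)OC | intermediate
5 | (R)-2,3-O-isopropylideneglyceraldehyde | O=C[C@H]1COC(C)(C)O1 | starting material
6 | lithium enolate of ester 4 | [Li+].COC([O-])=CC(C)(C)CC(C)(OC)OC | intermediate
7 | methyl 2-{[(4R)-2,2-dimethyl-1,3-dioxolan-4-yl](hydroxy)methyl}-5,5-dimethoxy-3,3-dimethylhexanoate (diastereomers at C6 and C7) | COC(=O)C(C(O)[C@H]1COC(C)(C)O1)C(C)(C)CC(C)(OC)OC | intermediate
8 | (5R)-4-hydroxy-5-(hydroxymethyl)-3-(2-methyl-4-oxopentan-2-yl)oxolan-2-one (diastereomers at C6 and C7) | OC[C@@H]1C(O)C(C(C)(C)CC(C)=O)C(=O)O1 | intermediate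
9 | (5R)-5-{[(tert-butyldiphenylsilyl)oxy]methyl}-4-hydroxy-3-(2-methyl-4-oxopentan-2-yl)oxolan-2-one | CC(C)(C)[Si](OC[C@@H]1C(O)C(C(C)(C)CC(C)=O)C(=O)O1)(c2ccccc2)c3ccccc3 | intermediate
10 | (5R)-5-{[(tert-butyldiphenylsilyl)oxy]methyl}-3-(2-methyl-4-oxopentan-2-yl)-2-oxooxolan-4-yl methanesulfonate | CC(C)(C)[Si](OC[C@@H]1C(OS(C)(=O)=O)C(C(C)(C)CC(C)=O)C(=O)O1)(c2ccccc2)c3ccccc3 | intermediate
11 | (5S)-5-{[(tert-butyldiphenylsilyl)oxy]methyl}-3-(2-methyl-4-oxopentan-2-yl)furan-2(5H)-one | CC(C)(C)[Si](OC[C@@H]1C=C(C(C)(C)CC(C)=O)C(=O)O1)(c2ccccc2)c3ccccc3 | intermediate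
12 | (5S)-3-{4-[(tert-butyldimethylsilyl)oxy]-2-methylpent-4-en-2-yl}-5-{[(tert-butyldiphenylsilyl)oxy]methyl}furan-2(5H)-one | CC(C)(C)[Si](OC[C@@H]1C=C(C(C)(C)CC(=C)O[Si](C)(C)C(C)(C)C)C(=O)O1)(c2ccccc2)c3ccccc3 | intermediate
13 | lithium lactolate from 12 and methyllithium (C5 epimers) | [Li+].CC(C)(C)[Si](OC[C@@H]1C=C(C(C)(C)CC(=C)O[Si](C)(C)C(C)(C)C)C(C)([O-])O1)(c2ccccc2)c3ccccc3 | intermediate
14 | tert-butyl{[(2S)-4-{4-[(tert-butyldimethylsilyl)oxy]-2-methylpent-4-en-2-yl}-5-methyl-5-[(trimethylsilyl)oxy]-2,5-dihydrofuran-2-yl]methoxy}diphenylsilane (C5 epimers) | CC(C)(C)[Si](OC[C@@H]1C=C(C(C)(C)CC(=C)O[Si](C)(C)C(C)(C)C)C(C)(O[Si](C)(C)C)O1)(c2ccccc2)c3ccccc3 | intermediate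
15 | ring-B oxocarbenium triflate (2-methyl-5H-furan-1-ium with the C6 enol silane arm and C8 silyloxymethyl group) | CC(C)(C)[Si](OC[C@@H]1C=C(C(C)(C)CC(=C)O[Si](C)(C)C(C)(C)C)C(C)=[O+]1)(c2ccccc2)c3ccccc3.[O-]S(=O)(=O)C(F)(F)F | intermediate
16 | (2S,7aR)-2-{[(tert-butyldiphenylsilyl)oxy]methyl}-4,4,7a-trimethyl-4,5,7,7a-tetrahydro-1-benzofuran-6(2H)-one | CC(C)(C)[Si](OC[C@@H]1C=C2C(C)(C)CC(=O)C[C@@]2(C)O1)(c3ccccc3)c4ccccc4 | intermediate
17 | (2S,6S,7aR)-2-{[(tert-butyldiphenylsilyl)oxy]methyl}-4,4,7a-trimethyl-2,4,5,6,7,7a-hexahydro-1-benzofuran-6-ol | CC(C)(C)[Si](OC[C@@H]1C=C2C(C)(C)C[C@H](O)C[C@@]2(C)O1)(c3ccccc3)c4ccccc4 | intermediate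
18 | (2S,6S,7aR)-2-(hydroxymethyl)-4,4,7a-trimethyl-2,4,5,6,7,7a-hexahydro-1-benzofuran-6-ol | OC[C@@H]1C=C2C(C)(C)C[C@H](O)C[C@@]2(C)O1 | intermediate
19 | (2S,6S,7aR)-6-hydroxy-4,4,7a-trimethyl-2,4,5,6,7,7a-hexahydro-1-benzofuran-2-carbaldehyde | O=C[C@@H]1C=C2C(C)(C)C[C@H](O)C[C@@]2(C)O1 | intermediate
20 | (2S,6S,7aR)-2-(2,2-dibromoethenyl)-4,4,7a-trimethyl-2,4,5,6,7,7a-hexahydro-1-benzofuran-6-ol | BrC(Br)=C[C@@H]1C=C2C(C)(C)C[C@H](O)C[C@@]2(C)O1 | intermediate
21 | dilithium salt of the C8 ethynyl C3 alkoxide | [Li+].[Li+].[C-]#C[C@@H]1C=C2C(C)(C)C[C@H]([O-])C[C@@]2(C)O1 | intermediate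
22 | methyl 3-{(2S,6S,7aR)-6-[(methoxycarbonyl)oxy]-4,4,7a-trimethyl-2,4,5,6,7,7a-hexahydro-1-benzofuran-2-yl}prop-2-ynoate | COC(=O)C#C[C@@H]1C=C2C(C)(C)C[C@H](OC(=O)OC)C[C@@]2(C)O1 | intermediate
23 | methyl (2Z)-3-{(2S,6S,7aR)-6-[(methoxycarbonyl)oxy]-4,4,7a-trimethyl-2,4,5,6,7,7a-hexahydro-1-benzofuran-2-yl}but-2-enoate | C/C(=C/C(=O)OC)[C@@H]1C=C2C(C)(C)C[C@H](OC(=O)OC)C[C@@]2(C)O1 | intermediate
24 | (2S,6S,7aR)-2-[(2Z)-4-hydroxybut-2-en-2-yl]-4,4,7a-trimethyl-2,4,5,6,7,7a-hexahydro-1-benzofuran-6-ol | C/C(=C/CO)[C@@H]1C=C2C(C)(C)C[C@H](O)C[C@@]2(C)O1 | intermediate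
25 | (2S,6S,7aR)-2-[(2Z)-4-bromobut-2-en-2-yl]-4,4,7a-trimethyl-2,4,5,6,7,7a-hexahydro-1-benzofuran-6-ol | C/C(=C/CBr)[C@@H]1C=C2C(C)(C)C[C@H](O)C[C@@]2(C)O1 | intermediate
26 | {(2Z)-3-[(2S,6S,7aR)-6-hydroxy-4,4,7a-trimethyl-2,4,5,6,7,7a-hexahydro-1-benzofuran-2-yl]but-2-en-1-yl}triphenylphosphonium bromide | [Br-].C/C(=C/C[P+](c3ccccc3)(c4ccccc4)c5ccccc5)[C@@H]1C=C2C(C)(C)C[C@H](O)C[C@@]2(C)O1 | intermediate
27 | (2E,4E,6E)-2,7-dimethylocta-2,4,6-trienedial | O=C/C(C)=C/C=C/C=C(C)/C=O | starting material
28 | triethyl phosphonoacetate | CCOC(=O)CP(=O)(OCC)OCC | starting material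
29 | ethyl (2E,4E,6E,8E)-4,9-dimethyl-10-oxodeca-2,4,6,8-tetraenoate | CCOC(=O)/C=C/C(C)=C/C=C/C=C(C)/C=O | intermediate
30 | ethyl (2E,4E,6E,8E,10Z,12Z)-13-[(2S,6S,7aR)-6-hydroxy-4,4,7a-trimethyl-2,4,5,6,7,7a-hexahydro-1-benzofuran-2-yl]-4,9-dimethyltetradeca-2,4,6,8,10,12-hexaenoate (11Z isomer of 31) | C/C(=C/C=C\C(C)=C\C=C\C=C(C)\C=C\C(=O)OCC)[C@@H]1C=C2C(C)(C)C[C@H](O)C[C@@]2(C)O1 | intermediate
31 | ethyl (2E,4E,6E,8E,10E,12Z)-13-[(2S,6S,7aR)-6-hydroxy-4,4,7a-trimethyl-2,4,5,6,7,7a-hexahydro-1-benzofuran-2-yl]-4,9-dimethyltetradeca-2,4,6,8,10,12-hexaenoate | C/C(=C/C=C/C(C)=C/C=C/C=C(C)/C=C/C(=O)OCC)[C@@H]1C=C2C(C)(C)C[C@H](O)C[C@@]2(C)O1 | intermediate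
32 | (2S,6S,7aR)-2-[(2Z,4E,6E,8E,10E,12E)-14-hydroxy-6,11-dimethyltetradeca-2,4,6,8,10,12-hexaen-2-yl]-4,4,7a-trimethyl-2,4,5,6,7,7a-hexahydro-1-benzofuran-6-ol | C/C(=C/C=C/C(C)=C/C=C/C=C(C)/C=C/CO)[C@@H]1C=C2C(C)(C)C[C@H](O)C[C@@]2(C)O1 | target

## Step count and least certain steps

Total: 20 steps. Longest linear sequence: 19 steps (steps 1–17, 19 and 20); step 18 is a one-step side branch.

**Step 9 (key step).** The most likely failure is loss of H8 from oxocarbenium ion 15, which gives the aromatic furan and erases C8, running faster than closure at the fully substituted C5. Closure at the vinylogous position C7 and weak facial control by the distant C8 substituent are the next concerns.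
Fallback, from 14 back to 16: anhydrous fluoride ((Me2N)3S+ Me3SiF2−, two equivalents, THF, −78 → −40 °C) should cleave the silyl ketal and the enol silane. The enolate so released should add to the unmasked C5 carbonyl in an intramolecular aldol addition, giving the β-hydroxy ketone (4Z)-4-[(2S)-3-{[tert-butyl(diphenyl)silyl]oxy}-2-hydroxypropylidene]-3-hydroxy-3,5,5-trimethylcyclohexan-1-one F1, with the C4–C5 bond made and no cation on the way. Pyridinium p-toluenesulfonate in CH2Cl2 should then ionise the tertiary allylic C5 hydroxyl, and O8 closes ring B by allylic etherification, which can no longer lead to a furan, returning to 16. The price is that C5 is then set in a reversible etherification and its epimers may have to be separated.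

**Step 7.** The amide base may remove H8, which is γ to the lactone carbonyl and thermodynamically more acidic than the ketone methyl. This would lead to a silyloxyfuran and loss of the only stereocentre.
Fallback, from 9 back to 12: the enol silane is installed before the C6=C7 bond exists, so that H8 is not yet acidic. The C7 hydroxyl of 9 is capped (Me3SiCl, imidazole) to give the trimethylsilyl ether F2. The ketone is enolised and silylated as in step 7 to give the enol silane F3. The trimethylsilyl ether alone is cleaved (K2CO3, MeOH, 0 °C) to give the hydroxy lactone enol silane F4. MsCl and Et3N then form the mesylate F5, which eliminates in the flask to 12.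

**Step 8.** The lithium lactolate 13 may open to the enone alkoxide and take up a second methyllithium, or the adduct may dehydrate to the furan during work-up.
Fallback, from 12 back to 14: the addition is quenched cold into pH 7 phosphate buffer and the neutral lactol (2S)-4-{4-[(tert-butyldimethylsilyl)oxy]-2-methylpent-4-en-2-yl}-2-{[(tert-butyldiphenylsilyl)oxy]methyl}-5-methyl-2,5-dihydrofuran-5-ol F6 is isolated without acid. It is then silylated under neutral conditions with N-(trimethylsilyl)imidazole in CH2Cl2 at 0 °C to give 14. This separates the addition from the trapping and allows the amount of methyllithium to be judged on the isolated lactol.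

**Step 19.** The allylic ylide from 26 may lose the 9Z geometry through its delocalised form, or expel the C8 oxygen in a vinylogous β-elimination that opens ring B; thermal relaxation of 30 may also be incomplete.
Fallback, from 24 and 29 back to 31: the polarity of the olefination is reversed so that no carbanion sits next to C8. Diol 24 is oxidised with MnO2 in CH2Cl2 to the (9Z)-enal (2Z)-3-[(2S,6S,7aR)-6-hydroxy-4,4,7a-trimethyl-2,4,5,6,7,7a-hexahydro-1-benzofuran-2-yl]but-2-enal F7. Aldehyde 29 is reduced with NaBH4 in EtOH at 0 °C to ethyl (2E,4E,6E,8E)-10-hydroxy-4,9-dimethyldeca-2,4,6,8-tetraenoate F8, which PPh3·HBr converts into the phosphonium bromide [(2E,4E,6E,8E)-10-ethoxy-2,7-dimethyl-10-oxodeca-2,4,6,8-tetraen-1-yl]triphenylphosphonium bromide F9. Wittig reaction of F7 with F9 (NaOEt, EtOH–CH2Cl2, then thermal relaxation as in step 19) gives 31.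

## Further compounds

F1 | step 9 | (4Z)-4-[(2S)-3-{[tert-butyl(diphenyl)silyl]oxy}-2-hydroxypropylidene]-3-hydroxy-3,5,5-trimethylcyclohexan-1-one (C5 epimers) | CC(C)(C)[Si](OC[C@@H](O)/C=C1/C(C)(C)CC(=O)CC1(C)O)(c2ccccc2)c3ccccc3
F2 | step 7 | (5R)-5-{[(tert-butyldiphenylsilyl)oxy]methyl}-3-(2-methyl-4-oxopentan-2-yl)-4-[(trimethylsilyl)oxy]oxolan-2-one | CC(C)(C)[Si](OC[C@@H]1C(O[Si](C)(C)C)C(C(C)(C)CC(C)=O)C(=O)O1)(c2ccccc2)c3ccccc3
F3 | step 7 | (5R)-3-{4-[(tert-butyldimethylsilyl)oxy]-2-methylpent-4-en-2-yl}-5-{[(tert-butyldiphenylsilyl)oxy]methyl}-4-[(trimethylsilyl)oxy]oxolan-2-one | CC(C)(C)[Si](OC[C@@H]1C(O[Si](C)(C)C)C(C(C)(C)CC(=C)O[Si](C)(C)C(C)(C)C)C(=O)O1)(c2ccccc2)c3ccccc3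
F4 | step 7 | (5R)-3-{4-[(tert-butyldimethylsilyl)oxy]-2-methylpent-4-en-2-yl}-5-{[(tert-butyldiphenylsilyl)oxy]methyl}-4-hydroxyoxolan-2-one | CC(C)(C)[Si](OC[C@@H]1C(O)C(C(C)(C)CC(=C)O[Si](C)(C)C(C)(C)C)C(=O)O1)(c2ccccc2)c3ccccc3
F5 | step 7 | (5R)-3-{4-[(tert-butyldimethylsilyl)oxy]-2-methylpent-4-en-2-yl}-5-{[(tert-butyldiphenylsilyl)oxy]methyl}-2-oxooxolan-4-yl methanesulfonate | CC(C)(C)[Si](OC[C@@H]1C(OS(C)(=O)=O)C(C(C)(C)CC(=C)O[Si](C)(C)C(C)(C)C)C(=O)O1)(c2ccccc2)c3ccccc3
F6 | step 8 | (2S)-4-{4-[(tert-butyldimethylsilyl)oxy]-2-methylpent-4-en-2-yl}-2-{[(tert-butyldiphenylsilyl)oxy]methyl}-5-methyl-2,5-dihydrofuran-5-ol (C5 epimers) | CC(C)(C)[Si](OC[C@@H]1C=C(C(C)(C)CC(=C)O[Si](C)(C)C(C)(C)C)C(C)(O)O1)(c2ccccc2)c3ccccc3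
F7 | step 19 | (2Z)-3-[(2S,6S,7aR)-6-hydroxy-4,4,7a-trimethyl-2,4,5,6,7,7a-hexahydro-1-benzofuran-2-yl]but-2-enal | C/C(=C/C=O)[C@@H]1C=C2C(C)(C)C[C@H](O)C[C@@]2(C)O1
F8 | step 19 | ethyl (2E,4E,6E,8E)-10-hydroxy-4,9-dimethyldeca-2,4,6,8-tetraenoate | CCOC(=O)/C=C/C(C)=C/C=C/C=C(C)/CO
F9 | step 19 | [(2E,4E,6E,8E)-10-ethoxy-2,7-dimethyl-10-oxodeca-2,4,6,8-tetraen-1-yl]triphenylphosphonium bromide | [Br-].CCOC(=O)/C=C/C(C)=C/C=C/C=C(C)/C[P+](c1ccccc1)(c2ccccc2)c3ccccc3
A1 | alternative 1 | C8 methyl acetal of the furanoid core carrying the (Z)-3-(tributylstannyl)but-2-enyloxy-diisopropylsilyl tether on O3 (C8 epimers) | COC1C=C2C(C)(C)C[C@H](O[Si](C(C)C)(C(C)C)OC/C=C(/C)[Sn](CCCC)(CCCC)CCCC)C[C@@]2(C)O1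
A2 | alternative 1 | silylene-bridged C15 furanoid with the temporary 11-membered ring | C/C(=C/CO[Si](C(C)C)(C(C)C)O3)[C@@H]1C=C2C(C)(C)C[C@H]3C[C@@]2(C)O1
A3 | alternative 2 | cis-7,8-epoxide of the 3-(tert-butyldimethylsilyloxy) β-ring enyne with a trimethylsilylethynyl group on C8 | C[Si](C)(C)C#C[C@H]1O[C@H]1C2=C(C)C[C@@H](O[Si](C)(C)C(C)(C)C)CC2(C)C
A4 | alternative 2 | 8-(trimethylsilylethynyl) furanoid core, 3-O-tert-butyldimethylsilyl ether | C[Si](C)(C)C#C[C@@H]1C=C2C(C)(C)C[C@H](O[Si](C)(C)C(C)(C)C)C[C@@]2(C)O1
A5 | alternative 3 | 3-iodo-2,5-dihydrofuran with C5 methyl, the C5 2-silyloxy-4-methylpent-4-enyl chain and the C8 silyloxymethyl group | CC(C)(C)[Si](C)(C)OC[C@@H]1C=C(I)[C@@](C)(C[C@@H](O[Si](C)(C)C(C)(C)C)CC(C)=C)O1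
A6 | alternative 3 | bicyclic furanoid core with C9 silyloxymethyl group, 3-O-tert-butyldimethylsilyl ether | CC(C)(C)[Si](C)(C)OC[C@@H]1C=C2C(C)(C)C[C@H](O[Si](C)(C)C(C)(C)C)C[C@@]2(C)O1
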